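## The problem

The target is a 7‑methoxy‑2,2‑dimethyl‑2H‑chromene (ring A plus the pyran ring; chromene numbering O1, C2–C4, C4a, C5–C8, C8a). C5 and C6 are bridged by three carbons, C5–Cc(H)–Cb(H)–CaH2–C6, so a five‑membered ring is fused to ring A. Cb and Cc are also part of a cyclobutane, completed by Cd, which carries a 3,4‑dihydroxyphenyl group, and by the quaternary carbon Ce (CMe2). There are three contiguous stereocentres, Cb (S), Cc (R) and Cd (S). The four/five ring fusion can only be cis, so the real choices are the absolute sense of the Cb/Cc pair and the position of the catechol ring on Cd, which is trans to ring A on the convex face. Because the three centres are locked on a small bicycle, one centre of known configuration can fix the other two. The catechol is easily oxidised, the chromene double bond is sensitive to acid, hydrogenation and anything that adds to styrenes, and the Cc–Cd bond is strained and doubly benzylic. Catechol and chromene are therefore revealed last, and the pyran ring is carried as a 4‑chromanone. Cd lies between a quaternary carbon and a tertiary benzylic carbon, so attaching the aryl group there is itself demanding. The enabling feature is that Cb–Cc is shared by both small rings. If it is cut, C5, C6, Ca, Cb, Ce, Cd and Cc form a benzo‑fused seven‑membered ring in which Cc=Cd is a styrene double bond and Cb is a carbinol carbon next to Ce. Cb is then 1,4 to Cc across the ring, which is the arrangement of an aryl homoallylic sulfonate.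

## Retrosynthesis

**Chromene and catechol (26 ⇒ 24 ⇒ 23).** The C3=C4 double bond of 26 is traced back to the C4 ketone of 24 (through the chromanol 25), and the two phenols to the benzyl ethers of 23. Carrying a chromanone removes the only other styrene from every earlier intermediate, which matters because the key step adds boron and copper to a styrene. The ketone also makes ring A less electron‑rich for the ozonolysis and the cross‑couplings. The forward steps must be mild: hydrogenolysis while no chromene is present, then dehydration of a very easily ionised benzylic alcohol.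

**The aryl–Cd bond (23 ⇒ 21 + 22; 21 ⇒ 20).** Cutting this bond leaves the trifluoroborate 21 (from the pinacol boronate 20) and 4‑bromo‑1,2‑bis(benzyloxy)benzene 22. Keeping boron on Cd, instead of carrying the aryl group through, is what lets the cyclobutane come from a borylcupration. The forward coupling must place the aryl group on the convex face at a crowded secondary carbon. A radical captured by nickel should do so under control of the bicycle, and the boron configuration from the key step points the same way.

**The shared bond Cb–Cc (20 ⇒ 18, through 19).** This cut opens both small rings at once and leaves the benzo‑fused cycloheptenyl mesylate 18, which has one stereocentre instead of three. The neighbouring cuts are weaker. Cutting Cc–Cd or Cb–Ce leads to cycloadditions that are hard to control in the absolute sense, and cutting the ring‑A bonds leaves the cyclobutane problem untouched. The forward reaction must add boron to Cd and copper to Cc from the face anti to the mesylate, and the benzylic copper 19 must then displace a secondary, neopentyl‑type sulfonate across the ring.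

**The seven‑membered ring (18 ⇒ 17 ⇒ 16 ⇒ 15).** The mesylate comes from the alcohol 17. Its Cc=Cd bond is cut by ring‑closing metathesis to the diene 16, and the C5–vinyl bond by cross‑coupling to the aryl triflate 15. Metathesis is preferred to an aldol or alkylation closure because it tolerates the free carbinol and needs only two terminal alkenes. Both alkenes are hindered, so the closure will need heat and dilution.

**The controlling stereocentre (15 ⇒ 11 + 12, through 13 and 14).** Cutting Cb–Ce gives the arylacetaldehyde 11 and a reverse‑prenyl nucleophile made from 3‑methylbuta‑1,2‑diene 12. One reagent‑controlled carbonyl addition then supplies Ce with both methyls, the vinyl group for the metathesis and the only stereocentre the route has to set. The forward step must be fast and non‑basic, because 11 is an enolisable arylacetaldehyde.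

**Ring A (11 ⇒ 9 ⇒ 8 ⇒ 6 ⇒ 5 ⇒ 4 ⇒ 1 + 2).** The aldehyde comes from the allyl group of 9, the triflate from the chelated phenol of 8, and the allyl group from a Claisen rearrangement of the 5‑allyl ether 6. The Claisen can only deliver to C6, so the C5 oxygen ends up next to the new carbon chain, where it becomes the handle for the vinyl group. 6 goes back through 5 to the chromanone 4, made from phloroglucinol 1 and 3‑methylbut‑2‑enoic acid 2.

## Roads not taken

Alternative 1: Ring A is made last. The cut goes through the two ring‑A bonds at C5 and C6. In the forward step the bromo bicyclo[3.2.0]heptenone A2, which already holds the cyclobutane, the gem‑dimethyl group and the protected catechol, reacts in a Diels–Alder reaction with the prenyl‑bearing ketene‑acetal diene A3. Loss of HBr and methanol gives the indanone A1 with methoxy, hydroxy and prenyl groups in place. This has real merits: the arene is assembled convergently, the chromene could be closed late from the prenyl phenol, and no cross‑coupling at the crowded Cd is needed. Its weakness is that A2 contains all three stereocentres and the whole cyclobutane, so the central problem is moved into a starting material. A1 also carries an extra benzylic ketone at Ca that must be deleted next to an acid‑sensitive prenyl phenol, and A3 is a labile tetrasubstituted diene. In convergence Alternative 1 is better. The chosen plan offers instead a step that creates the cyclobutane and its stereochemistry, fed by a ring‑A sequence of ordinary reactions.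

Alternative 2: Both cyclobutane bonds, Cb–Ce and Cc–Cd, are cut. The keteniminium ion from the arylacetamide A6 (Tf2O, collidine) would add across the double bond of the indene A5, and hydrolysis would give the exo‑aryl cyclobutanone A4. The regiochemistry is right, the aryl group arrives with the ring, and the exo position is the thermodynamic one next to a ketone. A5 is also only two steps from compound 9 of the present route. In step count to the carbon skeleton, and in avoiding the late coupling, this road is better. Its weak points lie after the cycloaddition. The cyclobutanone carbonyl must become CMe2 at a carbon flanked by two tertiary centres while the chromanone carbonyl, which answers to the same reagents, is present. The absolute configuration also depends on auxiliary control in an intermolecular cycloaddition to an indene, where the facial bias is uncertain. The chosen plan has the gem‑dimethyl group from the start and takes its absolute configuration from a dependable carbonyl addition.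

Alternative 3: The arene–CH2 bond (C6–Ca) and the arene–CH bond (C5–Cc) are cut. With Pd(OAc)2, tri(2‑furyl)phosphine, norbornene, Cs2CO3 and sodium formate, the chromene iodide A8 would be alkylated at its free ortho position by the cyclobutenylmethyl bromide A9 (Catellani reaction). The aryl–palladium bond would then add across the aryl cyclobutene and be reduced, giving the dibenzyl ether A7 of the target. This is the most convergent road: the chromene is present from the start, and syn arylpalladation followed by hydride delivery places the catechol ring trans to ring A by mechanism. Its longest linear sequence would be shorter than the chosen one, provided A9 is at hand. The drawbacks are several. A9 is an enantiopure, thermally fragile cyclobutene that needs its own asymmetric synthesis. Its bromide is β‑branched and slow to add to the palladacycle. The closing insertion into a trisubstituted cyclobutene competes with simple reduction. In A7 the benzyl ethers sit beside a chromene double bond, so hydrogenolysis is not available. The chosen plan is longer and linear, but each precursor of its key step is accessible by known reactions and it needs only one purchased element of chirality.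

Key step: step 11

Assumption: the prenylborane 13 is taken to follow the facial rule of the parent allylborane, so that the reagent derived from (−)‑α‑pinene adds to the Re face of RCH2CHO; 1, 2, 12, 22 and (+)‑Ipc2BH (Ipc = isopinocampheyl) are taken as purchasable.

Step 1
Reactants: 1 phloroglucinol; 2 3‑methylbut‑2‑enoic acid
Product: 4 5,7‑dihydroxy‑2,2‑dimethylchroman‑4‑one, via acylphloroglucinol enone 3 (not isolated)
Conditions: P2O5, MeSO3H, 70 °C
Reagents that add atoms: none
Why: Friedel–Crafts acylation of the symmetrical triphenol, then intramolecular oxa‑Michael addition of an ortho hydroxyl to the enone; symmetry removes any regiochemical question.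

Step 2
Reactants: 4 5,7‑dihydroxy‑2,2‑dimethylchroman‑4‑one
Product: 5 5‑hydroxy‑7‑methoxy‑2,2‑dimethylchroman‑4‑one
Conditions: MeI (1.05 equiv), K2CO3, acetone, rt
Reagents that add atoms: iodomethane, CI
Why: Williamson ether synthesis; the 5‑hydroxyl is hydrogen‑bonded to the carbonyl and reacts much more slowly, so the 7‑hydroxyl should be methylated selectively.

Step 3
Reactants: 5 5‑hydroxy‑7‑methoxy‑2,2‑dimethylchroman‑4‑one
Product: 6 5‑(allyloxy)‑7‑methoxy‑2,2‑dimethylchroman‑4‑one
Conditions: allyl bromide, K2CO3, DMF, 60 °C
Reagents that add atoms: allyl bromide, C=CCBr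
Why: Williamson ether synthesis under more forcing conditions, which alkylates the chelated phenol once the free one is capped.

Step 4
Reactants: 6 5‑(allyloxy)‑7‑methoxy‑2,2‑dimethylchroman‑4‑one
Product: 8 6‑allyl‑5‑hydroxy‑7‑methoxy‑2,2‑dimethylchroman‑4‑one, via Claisen dienone 7 (not isolated)
Conditions: N,N‑diethylaniline, 200 °C
Reagents that add atoms: none
Why: Aromatic Claisen rearrangement; C6 is the only free ortho position of the C5 allyl ether (the other is C4a), so the allyl group must arrive at C6, and tautomerisation restores the chelated phenol.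

Step 5
Reactants: 8 6‑allyl‑5‑hydroxy‑7‑methoxy‑2,2‑dimethylchroman‑4‑one
Product: 9 6‑allyl‑7‑methoxy‑2,2‑dimethyl‑4‑oxochroman‑5‑yl trifluoromethanesulfonate
Conditions: Tf2O, pyridine, CH2Cl2, 0 °C
Reagents that add atoms: trifluoromethanesulfonic anhydride, O=S(=O)(OS(=O)(=O)C(F)(F)F)C(F)(F)F
Why: O‑sulfonylation of the phenol; triflic anhydride is reactive enough for a chelated, flanked hydroxyl, and the product is the cross‑coupling handle at C5.

Step 6
Reactants: 9 6‑allyl‑7‑methoxy‑2,2‑dimethyl‑4‑oxochroman‑5‑yl trifluoromethanesulfonate
Product: 11 7‑methoxy‑2,2‑dimethyl‑4‑oxo‑6‑(2‑oxoethyl)chroman‑5‑yl trifluoromethanesulfonate, via secondary ozonide 10 (not isolated)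
Conditions: O3, CH2Cl2, −78 °C; PPh3, −78 °C to rt
Reagents that add atoms: ozone, [O-][O+]=O
Why: Ozonolysis with reductive work‑up; the terminal alkene reacts far faster than the arene, which is deactivated by the triflate and the ketone, and the aldehyde is used crude because it is enolisable.

Step 7
Reactants: 11 7‑methoxy‑2,2‑dimethyl‑4‑oxo‑6‑(2‑oxoethyl)chroman‑5‑yl trifluoromethanesulfonate; 12 3‑methylbuta‑1,2‑diene
Product: 15 6‑[(2S)‑2‑hydroxy‑3,3‑dimethylpent‑4‑enyl]‑7‑methoxy‑2,2‑dimethyl‑4‑oxochroman‑5‑yl trifluoromethanesulfonate, via prenylborane 13 (not isolated), via borinate ester 14 (not isolated)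
Conditions: (+)‑Ipc2BH (from (−)‑α‑pinene), 12, THF, −25 to 0 °C; then 11, −78 °C; NaBO3·4H2O, THF/H2O, rt
Reagents that add atoms: none
Why: Brown reverse prenylation: hydroboration of the allene gives the prenylborane, which adds to the aldehyde with allylic transposition through a closed chair (Zimmerman–Traxler) transition state. The isopinocampheyl groups from (−)‑α‑pinene direct attack to the Re face and so set the (S)‑carbinol Cb; the ketone does not react at −78 °C.

Step 8
Reactants: 15 6‑[(2S)‑2‑hydroxy‑3,3‑dimethylpent‑4‑enyl]‑7‑methoxy‑2,2‑dimethyl‑4‑oxochroman‑5‑yl trifluoromethanesulfonate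
Product: 16 6‑[(2S)‑2‑hydroxy‑3,3‑dimethylpent‑4‑enyl]‑7‑methoxy‑2,2‑dimethyl‑5‑vinylchroman‑4‑one
Conditions: tributyl(vinyl)stannane, Pd(PPh3)4, LiCl, 1,4‑dioxane, 100 °C
Reagents that add atoms: tributyl(vinyl)stannane, C=C[Sn](CCCC)(CCCC)CCCC
Why: Stille coupling of an aryl triflate; oxidative addition is helped by the ortho carbonyl, chloride speeds transmetalation from tin, and the free alcohol and remote alkene are tolerated.

Step 9
Reactants: 16 6‑[(2S)‑2‑hydroxy‑3,3‑dimethylpent‑4‑enyl]‑7‑methoxy‑2,2‑dimethyl‑5‑vinylchroman‑4‑one
Product: 17 benzo‑fused cycloheptenol: 7‑methoxy‑2,2‑dimethylchroman‑4‑one bridged C5–CH=CH–C(CH3)2–CH(OH)–CH2–C6, (S) at the carbinol carbon Cb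
Conditions: second‑generation Grubbs catalyst (H2IMes)(PCy3)Cl2Ru=CHPh, toluene (0.005 M), 80 °C
Reagents that add atoms: none
Why: Ring‑closing metathesis of two terminal alkenes to a seven‑membered ring, driven by loss of ethylene; the ring size allows only the cis styrene needed later, and the stereocentre is not touched.

Step 10
Reactants: 17 benzo‑fused cycloheptenol, (S) at Cb
Product: 18 methanesulfonate of 17, (S) at Cb
Conditions: MsCl, Et3N, CH2Cl2, 0 °C
Reagents that add atoms: methanesulfonyl chloride, CS(=O)(=O)Cl
Why: O‑mesylation through sulfene, which is insensitive to the neighbouring quaternary carbon; only the O–S bond forms, so the configuration at Cb is kept.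

Step 11
Reactants: 18 methanesulfonate of 17, (S) at Cb
Product: 20 tricyclic cyclobutyl pinacol boronate (7‑methoxy‑2,2‑dimethylchroman‑4‑one with the ring C5–Cc–Cb–Ca–C6 cis‑fused to the cyclobutane Cb–Cc–Cd–Ce; Bpin on Cd trans to ring A; Cb S; Cc S; Cd S), via benzylic copper intermediate 19 (not isolated)
Conditions: CuCl (10 mol%), Xantphos (10 mol%), B2pin2 (1.5 equiv), KOtBu (1.2 equiv), THF, rt to 40 °C, 18 added last
Reagents that add atoms: bis(pinacolato)diboron, CC1(C)OB(OC1(C)C)B1OC(C)(C)C(C)(C)O1
Why: Proposed new method: the closest known reaction is the copper‑catalysed borylative cyclisation of acyclic (Z)‑aryl homoallylic sulfonates to trans‑2‑arylcyclobutyl boronates; here the sulfonate is secondary, neopentyl‑type and placed across a seven‑membered ring. A Xantphos boryl copper complex formed from CuCl, KOtBu and B2pin2 adds syn across the styrene bond of 18, boron to Cd next to CMe2 and copper to the benzylic Cc, where the aryl ring and its ortho carbonyl stabilise the carbon–copper bond (19). The benzylic copper then displaces the mesylate at Cb from the back, with retention at Cc and inversion at Cb; this is a 4‑exo‑tet closure of the cyclobutane (Cc–Cd–Ce–Cb) and, counted through ring A (Cc–C5–C6–Ca–Cb), at the same time a 5‑exo‑tet closure of the cyclopentane. Cb is set by inversion of the (S)‑mesylate, Cc by the fact that only a copper placed anti to the mesylate can reach the back of the C–O bond (hence the cis fusion), and Cd by the syn addition, which after closure leaves boron trans to ring A. The step needs copper‑at‑benzylic regioselectivity, which the electron‑poor styrene should give, and addition anti to the mesylate, which is favoured because the mesylate shields its own face; the syn adduct cannot cyclise, so a lapse costs yield and not stereochemical purity. The quaternary carbon lies inside the forming ring, so it should help closure (gem‑dialkyl effect) instead of blocking the back side as in an intermolecular neopentyl substitution, and the chromanone carbonyl, deactivated by its ortho and para oxygen donors, should be left alone.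

Step 12
Reactants: 20 tricyclic cyclobutyl pinacol boronate
Product: 21 potassium trifluoroborate of 20 (BF3K on Cd, trans to ring A; Cb S, Cc S, Cd S)
Conditions: KHF2, MeOH/H2O, rt; pinacol removed by repeated evaporation from MeOH/H2O
Reagents that add atoms: potassium hydrogen difluoride, [K+].[F-].F
Why: Standard exchange of a pinacol boronate for the trifluoroborate by fluoride; no bond at carbon changes, so the three stereocentres are carried over.

Step 13
Reactants: 21 potassium trifluoroborate of 20; 22 4‑bromo‑1,2‑bis(benzyloxy)benzene
Product: 23 tricyclic chromanone with a 3,4‑bis(benzyloxy)phenyl group on Cd, trans to ring A (Cb S, Cc R, Cd S)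
Conditions: [Ir(dF(CF3)ppy)2(bpy)]PF6 (2.5 mol%), NiCl2·glyme (5 mol%), 4,4′‑di‑tert‑butyl‑2,2′‑bipyridine (5 mol%), Cs2CO3, 1,4‑dioxane, blue LEDs, rt
Reagents that add atoms: none
Why: Photoredox/nickel cross‑coupling of a secondary alkyl trifluoroborate with an aryl bromide (single‑electron transmetalation). Oxidation of 21 gives the cyclobutyl radical at Cd, which the arylnickel species should capture on the convex face, anti to ring A and its peri carbonyl, so the aryl group ends up where boron was; Cb and Cc are not involved.

Step 14
Reactants: 23 tricyclic chromanone with a 3,4‑bis(benzyloxy)phenyl group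
Product: 24 tricyclic chromanone with a 3,4‑dihydroxyphenyl group on Cd (Cb S, Cc R, Cd S)
Conditions: H2 (1 atm), Pd/C, EtOAc/MeOH, rt
Reagents that add atoms: none
Why: Hydrogenolysis of aryl benzyl ethers; it is done at the ketone stage because no chromene double bond is yet present, and at 1 atm and rt the aryl ketone and the cyclobutane should survive.

Step 15
Reactants: 24 tricyclic chromanone with a 3,4‑dihydroxyphenyl group
Product: 26 target CNP0207533.1 (chromene; Cb S; Cc R; Cd S), via chroman‑4‑ol 25 (not isolated)
Conditions: NaBH4, MeOH/THF, 0 °C to rt; aqueous NH4Cl work‑up; then p‑TsOH·H2O (cat.), toluene, 60 °C, under argon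
Reagents that add atoms: none
Why: Carbonyl reduction to the chroman‑4‑ol (mixture of C4 epimers, of no consequence), then acid‑catalysed E1 dehydration; the C4 cation is stabilised by the ring oxygen and the 7‑methoxy group, so mild acid should suffice and the three stereocentres are remote from the reacting carbon.

**Compound list**

1 | phloroglucinol | Oc1cc(O)cc(O)c1 | starting material
2 | 3‑methylbut‑2‑enoic acid | CC(C)=CC(O)=O | starting material
3 | 3‑methyl‑1‑(2,4,6‑trihydroxyphenyl)but‑2‑en‑1‑one | CC(C)=CC(=O)c1c(O)cc(O)cc1O | intermediate
4 | 5,7‑dihydroxy‑2,2‑dimethylchroman‑4‑one | Oc1cc2OC(C)(C)CC(=O)c2c(O)c1 | intermediate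
5 | 5‑hydroxy‑7‑methoxy‑2,2‑dimethylchroman‑4‑one | COc1cc2OC(C)(C)CC(=O)c2c(O)c1 | intermediate
6 | 5‑(allyloxy)‑7‑methoxy‑2,2‑dimethylchroman‑4‑one | COc1cc2OC(C)(C)CC(=O)c2c(OCC=C)c1 | intermediate
7 | 6‑allyl‑7‑methoxy‑2,2‑dimethyl‑2,3‑dihydrochromene‑4,5(6H)‑dione (Claisen dienone, C6 racemic) | COC1=CC2=C(C(=O)CC(C)(C)O2)C(=O)C1CC=C | intermediate
8 | 6‑allyl‑5‑hydroxy‑7‑methoxy‑2,2‑dimethylchroman‑4‑one | COc1cc2OC(C)(C)CC(=O)c2c(O)c1CC=C | intermediate
9 | 6‑allyl‑7‑methoxy‑2,2‑dimethyl‑4‑oxochroman‑5‑yl trifluoromethanesulfonate | COc1cc2OC(C)(C)CC(=O)c2c(OS(=O)(=O)C(F)(F)F)c1CC=C | intermediate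
10 | secondary ozonide of 9 (1,2,4‑trioxolan‑3‑ylmethyl group on C6, ozonide carbon racemic) | COc1cc2OC(C)(C)CC(=O)c2c(OS(=O)(=O)C(F)(F)F)c1CC1OCOO1 | intermediate
11 | 7‑methoxy‑2,2‑dimethyl‑4‑oxo‑6‑(2‑oxoethyl)chroman‑5‑yl trifluoromethanesulfonate | COc1cc2OC(C)(C)CC(=O)c2c(OS(=O)(=O)C(F)(F)F)c1CC=O | intermediate
12 | 3‑methylbuta‑1,2‑diene | CC(C)=C=C | starting material
13 | (3‑methylbut‑2‑enyl)bis(isopinocampheyl)borane, isopinocampheyl groups from (−)‑α‑pinene | CC(C)=CCB([C@H]1C[C@H]2C[C@@H]([C@@H]1C)C2(C)C)[C@H]1C[C@H]2C[C@@H]([C@@H]1C)C2(C)C | intermediate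
14 | bis(isopinocampheyl)borinate ester of 15 | COc1cc2OC(C)(C)CC(=O)c2c(OS(=O)(=O)C(F)(F)F)c1C[C@H](OB([C@H]1C[C@H]2C[C@@H]([C@@H]1C)C2(C)C)[C@H]1C[C@H]2C[C@@H]([C@@H]1C)C2(C)C)C(C)(C)C=C | intermediate
15 | 6‑[(2S)‑2‑hydroxy‑3,3‑dimethylpent‑4‑enyl]‑7‑methoxy‑2,2‑dimethyl‑4‑oxochroman‑5‑yl trifluoromethanesulfonate | COc1cc2OC(C)(C)CC(=O)c2c(OS(=O)(=O)C(F)(F)F)c1C[C@H](O)C(C)(C)C=C | intermediate
16 | 6‑[(2S)‑2‑hydroxy‑3,3‑dimethylpent‑4‑enyl]‑7‑methoxy‑2,2‑dimethyl‑5‑vinylchroman‑4‑one | COc1cc2OC(C)(C)CC(=O)c2c(C=C)c1C[C@H](O)C(C)(C)C=C | intermediate
17 | benzo‑fused cycloheptenol (chromanone bridged C5–CH=CH–CMe2–CH(OH)–CH2–C6; Cb S) | COc1cc2OC(C)(C)CC(=O)c2c2c1C[C@H](O)C(C)(C)C=C2 | intermediate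
18 | methanesulfonate of 17 (Cb S) | COc1cc2OC(C)(C)CC(=O)c2c2c1C[C@H](OS(C)(=O)=O)C(C)(C)C=C2 | intermediate
19 | β‑boryl benzylic copper intermediate (copper on Cc, Bpin on Cd, both anti to the mesylate; Xantphos on copper not drawn) | COc1cc2OC(C)(C)CC(=O)c2c2c1C[C@H](OS(C)(=O)=O)C(C)(C)[C@@H](B1OC(C)(C)C(C)(C)O1)[C@H]2[Cu] | intermediate
20 | tricyclic cyclobutyl pinacol boronate (Bpin on Cd trans to ring A; Cb S, Cc S, Cd S) | COc1cc2OC(C)(C)CC(=O)c2c2c1C[C@H]1[C@@H]2[C@H](B3OC(C)(C)C(C)(C)O3)C1(C)C | intermediate
21 | potassium trifluoroborate of 20 (Cb S, Cc S, Cd S) | COc1cc2OC(C)(C)CC(=O)c2c2c1C[C@H]1[C@@H]2[C@H]([B-](F)(F)F)C1(C)C.[K+] | intermediate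
22 | 4‑bromo‑1,2‑bis(benzyloxy)benzene | Brc1ccc(OCc2ccccc2)c(OCc2ccccc2)c1 | starting material
23 | tricyclic chromanone with 3,4‑bis(benzyloxy)phenyl on Cd, trans to ring A (Cb S, Cc R, Cd S) | COc1cc2OC(C)(C)CC(=O)c2c2c1C[C@H]1[C@@H]2[C@H](c2ccc(OCc3ccccc3)c(OCc3ccccc3)c2)C1(C)C | intermediate
24 | tricyclic chromanone with 3,4‑dihydroxyphenyl on Cd (Cb S, Cc R, Cd S) | COc1cc2OC(C)(C)CC(=O)c2c2c1C[C@H]1[C@@H]2[C@H](c2ccc(O)c(O)c2)C1(C)C | intermediate
25 | chroman‑4‑ol of 24 (C4 epimers; Cb S, Cc R, Cd S) | COc1cc2OC(C)(C)CC(O)c2c2c1C[C@H]1[C@@H]2[C@H](c2ccc(O)c(O)c2)C1(C)C | intermediate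
26 | CNP0207533.1 (Cb S, Cc R, Cd S) | COc1cc2c(c3c1C[C@H]1[C@@H]3[C@H](c3ccc(O)c(O)c3)C1(C)C)C=CC(C)(C)O2 | target

**Step count and risks**

Total step count: 15. Longest linear sequence: 15 steps, from 1 to 26; 12 and 22 enter as purchased materials.

Step 11 (key step, new method). The most likely failure is that the transannular displacement at the secondary, neopentyl‑type carbon is too slow. The benzylic copper intermediate would then be protonated, or the alkoxide would eliminate the mesylate toward the benzylic CH2. A second loss is addition of boron and copper on the face syn to the mesylate, which cannot close and lowers the yield only. Adding 18 last to the pre‑formed boryl copper, with the alkoxide kept bound to excess diboron, is the first adjustment. The fallback uses known chemistry, sets out from 9 and returns at 23, with the aryl group on the alkene before the four‑membered ring is made. Cross‑metathesis of 9 with 2‑methylbut‑2‑ene (second‑generation Grubbs catalyst) would give the 6‑prenyl triflate F1. Suzuki–Miyaura coupling (Pd(OAc)2, SPhos, K3PO4, toluene/H2O) with the (E)‑styrylboronate F2, made from 22 and vinylboronic acid pinacol ester by a Heck reaction (Pd(P(t‑Bu)3)2, i‑Pr2NH, toluene), would give the (E)‑stilbene F3. Irradiation with blue light and [Ir(dF(CF3)ppy)2(dtbbpy)]PF6 as triplet sensitiser should then close the cyclobutane by intramolecular [2+2] cycloaddition, a reaction type well known for styrenes tethered to alkenes. The five‑membered ring closes first (5‑exo), and radical recombination places the aryl group exo. This gives 23 together with its enantiomer F4, which must be removed by chromatography on a chiral stationary phase. The price is half the material and the loss of reagent‑based absolute control.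

Step 13. The cyclobutyl radical is flanked by a quaternary and a tertiary carbon, so capture by nickel may be slow and the radical may be reduced or dimerise. Oxidative addition of the electron‑rich bromide may lag, and facial selectivity at Cd may be incomplete. The fallback, from 21 (with 22) to 23, changes from radical capture to a two‑electron, stereospecific Suzuki–Miyaura coupling (Pd(OAc)2, n‑BuP(1‑adamantyl)2, Cs2CO3, toluene/H2O, 100 °C). Transmetalation of small‑ring cycloalkyl boron reagents is expected to go with retention, so the boron configuration from step 11 would be used directly; no new compound is involved.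

Step 9. Both alkenes are hindered (a 2,6‑disubstituted styrene and a vinyl group on a quaternary carbon), so ring closure may lose to intermolecular metathesis or catalyst decay. The Stille coupling before it can also be diverted by insertion of the aryl–palladium bond into the tethered alkene. The fallback, from 15 to 17, closes the ring by that insertion on purpose. An intramolecular Heck reaction under neutral, chloride‑containing conditions (Pd(OAc)2, P(o‑tol)3, LiCl, Et3N, DMF, 90 °C) should place the aryl group on the terminal alkene carbon (7‑endo), because the internal carbon is next to the quaternary centre. β‑Hydride elimination can then only give the styrene of 17. This removes one step and makes no new compound.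

Step 7. The risks are incomplete facial control, which would lower the enantiomeric purity of every later compound, and aldol loss of the enolisable aldehyde before it is trapped. The fallback, from 11 (with 12) to 15, replaces the chiral reagent by a chiral catalyst: iridium‑catalysed transfer‑hydrogenative tert‑prenylation ([Ir(cod)Cl]2, the SEGPHOS enantiomer that gives the (S)‑alcohol, Cs2CO3, 3‑nitrobenzoic acid, propan‑2‑ol, toluene, 60 °C). The allene is turned into an allyliridium nucleophile in the flask; no new compound is involved.

Step 15. The C4 cation formed during dehydration may be trapped by the chromene product or by the electron‑rich catechol ring, and the free catechol may be oxidised by air during handling. The fallback, from 24 to 26, avoids the cation. Silylation (TBSCl, imidazole, DMF) would give the bis(silyl) ether F5. Tf2O and 2,6‑di‑tert‑butyl‑4‑methylpyridine would convert the ketone into the enol triflate F6. Palladium‑catalysed formate reduction (Pd(OAc)2, PPh3, Bu3N, HCO2H, DMF, 60 °C) would give the silylated chromene F7. Buffered fluoride (Bu4NF, AcOH, THF, 0 °C) would then release 26.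

**Further compounds**

F1 | step 11 | 7‑methoxy‑2,2‑dimethyl‑6‑(3‑methylbut‑2‑enyl)‑4‑oxochroman‑5‑yl trifluoromethanesulfonate | COc1cc2OC(C)(C)CC(=O)c2c(OS(=O)(=O)C(F)(F)F)c1CC=C(C)C
F2 | step 11 | 2‑[(E)‑2‑(3,4‑bis(benzyloxy)phenyl)vinyl]‑4,4,5,5‑tetramethyl‑1,3,2‑dioxaborolane | CC1(C)OB(/C=C/c2ccc(OCc3ccccc3)c(OCc3ccccc3)c2)OC1(C)C
F3 | step 11 | 5‑[(E)‑2‑(3,4‑bis(benzyloxy)phenyl)vinyl]‑7‑methoxy‑2,2‑dimethyl‑6‑(3‑methylbut‑2‑enyl)chroman‑4‑one | COc1cc2OC(C)(C)CC(=O)c2c(/C=C/c2ccc(OCc3ccccc3)c(OCc3ccccc3)c2)c1CC=C(C)C
F4 | step 11 | enantiomer of 23 (Cb R, Cc S, Cd R) | COc1cc2OC(C)(C)CC(=O)c2c2c1C[C@@H]1[C@H]2[C@@H](c2ccc(OCc3ccccc3)c(OCc3ccccc3)c2)C1(C)C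
F0 | step 13 | none | none
F0 | step 9 | none | none
F0 | step 7 | none | none
F5 | step 15 | bis(tert‑butyldimethylsilyl) ether of 24 | COc1cc2OC(C)(C)CC(=O)c2c2c1C[C@H]1[C@@H]2[C@H](c2ccc(O[Si](C)(C)C(C)(C)C)c(O[Si](C)(C)C(C)(C)C)c2)C1(C)C
F6 | step 15 | enol triflate of F5 (C3=C4, triflate on C4) | COc1cc2OC(C)(C)C=C(OS(=O)(=O)C(F)(F)F)c2c2c1C[C@H]1[C@@H]2[C@H](c2ccc(O[Si](C)(C)C(C)(C)C)c(O[Si](C)(C)C(C)(C)C)c2)C1(C)C
F7 | step 15 | bis(tert‑butyldimethylsilyl) ether of 26 | COc1cc2OC(C)(C)C=Cc2c2c1C[C@H]1[C@@H]2[C@H](c2ccc(O[Si](C)(C)C(C)(C)C)c(O[Si](C)(C)C(C)(C)C)c2)C1(C)C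
A1 | alternative 1 | prenylated hydroxy methoxy indanone fused to the aryl cyclobutane | COc1cc(O)c(CC=C(C)C)c2c1C(=O)[C@H]1[C@@H]2[C@H](c2ccc(OCc3ccccc3)c(OCc3ccccc3)c2)C1(C)C
A2 | alternative 1 | 3‑bromo bicyclo[3.2.0]hept‑3‑en‑2‑one with gem‑dimethyl and 3,4‑bis(benzyloxy)phenyl on the cyclobutane | O=C1[C@H]2[C@@H](C=C1Br)[C@H](c1ccc(OCc3ccccc3)c(OCc3ccccc3)c1)C2(C)C
A3 | alternative 1 | 1,1‑dimethoxy‑7‑methyl‑3‑(trimethylsilyloxy)octa‑1,3,6‑triene | COC(OC)=CC(O[Si](C)(C)C)=CCC=C(C)C
A4 | alternative 2 | exo‑aryl cyclobutanone fused to the indane‑chromanone | COc1cc2OC(C)(C)CC(=O)c2c2c1C[C@H]1[C@@H]2[C@H](c3ccc(OCc4ccccc4)c(OCc4ccccc4)c3)C1=O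
A5 | alternative 2 | indene of ring A on the chromanone (C5–CH=CH–CH2–C6) | COc1cc2OC(C)(C)CC(=O)c2c2c1CC=C2
A6 | alternative 2 | 2‑(3,4‑bis(benzyloxy)phenyl)‑1‑[(2R,5R)‑2,5‑dimethylpyrrolidin‑1‑yl]ethanone | C[C@@H]1CC[C@@H](C)N1C(=O)Cc1ccc(OCc2ccccc2)c(OCc2ccccc2)c1
A7 | alternative 3 | dibenzyl ether of 26 | COc1cc2c(c3c1C[C@H]1[C@@H]3[C@H](c3ccc(OCc4ccccc4)c(OCc4ccccc4)c3)C1(C)C)C=CC(C)(C)O2
A8 | alternative 3 | 5‑iodo‑7‑methoxy‑2,2‑dimethyl‑2H‑chromene | COc1cc2OC(C)(C)C=Cc2c(I)c1
A9 | alternative 3 | [3‑(3,4‑bis(benzyloxy)phenyl)‑4,4‑dimethylcyclobut‑2‑enyl]methyl bromide, single enantiomer | BrC[C@H]1C=C(c2ccc(OCc3ccccc3)c(OCc3ccccc3)c2)C1(C)C
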